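(The runs come from a simulation for an exercise, and the scatter is random.)

At 8.0 min you read the flasks below, and what I leave you is my bet on one fork.

the same everywhere: Sbt 0.50 mM

|  | Rea | Rea2 | remark | time |
|---|---|---|---|---|
| dawn | 2.5 equiv | 1.5 equiv | run made earlier |  |
| winter | 3.5 equiv | 1.5 equiv | run made earlier |  |
| noon | 5.5 equiv | 1.5 equiv | run made earlier |  |
| south-east | 2.50 equiv (fed, over 3.0 min) | 1.50 equiv | all else is in the flask from the start; the feed brings no volume worth counting | 8.0 min |
| east | 2.50 equiv | 1.50 equiv (fed, over 50 s) | all else is in the flask from the start; the feed brings no volume worth counting | 8.0 min |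
| north-west | 2.50 equiv | 1.50 equiv (fed, over 3.0 min) | all else is in the flask from the start; the feed brings no volume worth counting | 8.0 min |
| south-west | 2.50 equiv | 1.50 equiv | everything together at the start | 8.0 min |

| run | time / min | Rea.Int / % |
|---|---|---|
| dawn | 0.667 | 17.2 |
| dawn | 1.00 | 13.9 |
| dawn | 2.00 | 9.9 |
| dawn | 3.00 | 10.9 |
| dawn | 5.00 | 9.9 |
| dawn | 8.00 | 9.3 |
| winter | 0.667 | 19.3 |
| winter | 1.00 | 16.3 |
| winter | 2.00 | 11.7 |
| winter | 3.00 | 12.1 |
| winter | 5.00 | 11.1 |
| winter | 8.00 | 12.9 |
| noon | 0.667 | 24.4 |
| noon | 1.00 | 21.0 |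
| noon | 2.00 | 14.2 |
| noon | 3.00 | 14.7 |
| noon | 5.00 | 15.2 |
| noon | 8.00 | 13.4 |

(readings scatter by 1 percentage point)

* the flask with the highest amount of Rea.Int, in percent of the Sbt charged ("all alike" if they lie within 1.5 percentage points) (south-east / east / north-west / south-west / all alike)
* final Rea.Int, as a percentage of the Sbt charged, in south-east
* final Rea.Int, as a percentage of the Sbt charged, in east
* final Rea.Int, as a percentage of the Sbt charged, in north-west
* final Rea.Int, as a percentage of the Sbt charged, in south-west

- a reading or a percentage of Rea.Int counts all its forms, free or not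

Every earlier run is already falling after its first reading at 0.667 min, so I take the making of Rea.Int to be over by then, and the flat readings from 2.00 min average 10.0 % in dawn and 14.4 % in noon. I suppose that Sbt passes through a short-lived Int, which Rea turns into Rea.Int and Rea2 takes away, so one molecule is lost at that fork with the chance q = S c(Rea2) / (c(Rea) + S c(Rea2)). If a fixed part of the Rea branch stays on the plateau, dawn and noon give the selectivity factor S, how many times faster Rea2 takes Int than Rea does at equal concentration, of 2.10, and a kept part of 22.6 %, both of them readings that carry the scatter of those runs.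

I take as my window the time up to that first reading, and over it a steady feed has brought in, on average, the charge times the window over twice the feed time, which is 0.167 equiv of Rea2 in north-west. So q is 12.3 % in north-west, 33.6 % in east, 55.8 % in south-west and 91.9 % in south-east. I expect Rea.Int of 19.8 %, 15.0 %, 10.0 % and 1.83 % in that order, north-west highest. Leave the Rea2 feed slow, since the quicker feed of east carries the larger q.

The forecast parts from me on the feed: it names south-east, with 45 % there, 8.5 % in east, 8 % in north-west and 9.5 % in south-west, holding that “Feeding Rea lets Rea2 die before much Rea.Int exists”.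

The flasks give 25.0 % in north-west, 19.5 % in east, 9.56 % in south-west and 1.48 % in south-east.

    Rea + Int → Rea.Int (k = 5200 M⁻¹ s⁻¹)
    Rea2 + Rea.Int ⇌ Int2, settled at all times (K = 1800 M⁻¹)
    Rea2 + Int → Rea2.Int (k = 18000 M⁻¹ s⁻¹)
    Rea.Int ⇌ Sdp2 (K = 5.00, k = 0.0620 s⁻¹)
    Sbt + Rea.Int → Sdp (k = 16.0 M⁻¹ s⁻¹)
    Sbt → Int (k = 0.0670 s⁻¹)

The half-life of Sbt by its making of Int, 0.17 min in south-west, is far shorter than the slow feed's 3.0 min. In north-west 96 % of that making up to 8.0 min lies behind at 0.800 min, and Rea2.Int ends at 10.8 % against my q of 12.3 %.

For the neighbour of north-west charged with 6.00 equiv of Rea2, the same S gives q of 36.0 %. That flask holds Rea2.Int at 29.6 % and Rea.Int at 35.7 %, more than my kept part of 22.6 %.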